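The easy step first: every coupling sets free one acid, and that acid has to be paid for.

| flask | electrophile | nucleophile | protic impurity | time |
|---|---|---|---|---|
| north | 1.0 mM | 0.950 mM | 0.200 mM | 15 s |
| south-west | 1.0 mM | 1.90 mM | 0.200 mM | 15 s |
| south-east | 1.0 mM | 3.80 mM | 0.200 mM | 15 s |

    electrophile + nucleophile → acid set free + target (k1 = 580 M⁻¹ s⁻¹)
    nucleophile + acid set free ⇌ protonated nucleophile, settled at all times (K2 = 1.8 × 10⁶ M⁻¹)
    nucleophile + protic impurity → quenched reagent (k3 = 2000 M⁻¹ s⁻¹)
    electrophile + target → side product (k4 = 230 M⁻¹ s⁻¹)
    crystals ⇌ target, rate k5*(cs5 - [target]) while solid is left; crystals form when [target] > cs5 (cs5 = 0.17 mM, k5 = 48 s⁻¹)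

1. part of the electrophile that has reacted at the end, north
2. part of the electrophile that has reacted at the end, south-west
3. part of the electrophile that has reacted at the end, south-east
4. what raising the concentration of nucleophile from its lowest to its highest value here does to the part of the electrophile that has reacted (changes below 5 percentage points count as none) (it rises / it falls / no change)

- in percentages every species weighs as the electrophile in it: one side product counts as two
- for target the crystals are counted in
- as a solid, counted per litre of solution: crystals
- run time (north): 15 s

In north, K2 times the charged [nucleophile] is 1710, far above one, so the acid goes onto a second nucleophile and each coupling costs two. Step 3 costs one more nucleophile per impurity. That gives us the coupling allowance: the nucleophile charge less the impurity charge, divided by two. In north it is 0.375 mM, in south-west 0.850 mM and in south-east 1.80 mM. Against 1.0 mM of electrophile, this reckoning makes nucleophile the limiting reagent in north and south-west, but not in south-east.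

Electrophile beyond the allowance still has step 4. The allowances of north and south-west both stand above the 0.17 mM that dissolves, so as a rough step we hold [target] at that level in both and let the electrophile beyond the allowance decay pseudo-first-order, keeping a fraction 0.556 over the run. We commit to 65.2% reacted in north and 91.7% in south-west. The allowance of south-east stands above its electrophile charge, so there we write complete reaction.

The weak link is paying the impurity in full: steps 1 and 3 compete for nucleophile. Leaving step 4 aside, ln of the impurity fraction left moves 3.45 times ln of the electrophile fraction left. At the allowance, north keeps 19.8% of its impurity, so its allowance becomes 0.395 mM and its estimate 66.3%. South-west keeps 0.144%, and its allowance stands.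

The forecast gives 66%, 93% and 100%, and says it rises, on the ground that “Each coupling uses two nucleophiles, because the released acid protonates a second one”. The simulation gives 67.6%, 93.4% and >99.9%: it rises, by 32 percentage points. The main reason is the difference in nucleophile charge: with that difference taken away, south-east reaches 67.6% instead of >99.9%.

With step 4 switched off, north reaches 41.5% instead of 67.6%, close to the reforged allowance as a share of the charge, 39.5%. So 26 points of north's reacted part is a part owed to target eating electrophile, not to coupling.

Take the neighbour flask, south-west with 0.76 mM of nucleophile. Its allowance is 0.280 mM, reforged to 0.312 mM, which gives 61.7% reacted. The computed flask gives 57.8%, with side product holding most of the electrophile.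

All constants are assumed; what happens was integrated by code.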